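## Retrosynthetic overview

1. The target comes from its tetra-O-benzyl ether by hydrogenolysis; before that, the chromanone ring is closed last by an oxidative C–O bond formation (ketal) at the benzylic C–H of a 2-(4-hydroxyphenyl)dihydrofuran.
2. The dihydrofuran ring comes from a catalyst-controlled C–O ring closure of an α-aryl-4-hydroxychalcone through its para-quinone methide tautomer (the new step); this sets the ring-fusion stereocentre.
3. The chalcone comes from a Knoevenagel condensation of a deoxybenzoin with 4-hydroxybenzaldehyde; the deoxybenzoin comes from a Pd-catalysed ketone α-arylation of tribenzyl phloroacetophenone with an 8-bromoflavan.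
4. The (2R)-8-bromoflavan comes from racemic naringenin: 7-O-MOM protection, Ru transfer-hydrogenation kinetic resolution, deoxygenation, benzylation, C-8 bromination.
5. Ring order: flavan pyran (preformed in naringenin), then dihydrofuran, then chromanone/ketal.

Assumption: the target is read from the SMILES as (2S,3S) at the ketal and ring-fusion carbons (flavanone numbering) and (2R) in the flavan, and the (R)-acid of step 10 is taken to give the (8R,9R) series (the mirror-image acid is used if the sense proves opposite).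

## Route

Step 1
Reactants: 1 rac-naringenin
Product: 2 rac-5-hydroxy-2-(4-hydroxyphenyl)-7-(methoxymethoxy)chroman-4-one
Conditions: MOMCl (1.05 equiv), K2CO3, acetone, 0 °C to rt
Reagents that add atoms: chloromethyl methyl ether, COCCl
Why: Williamson O-alkylation; the 7-OH (para to the carbonyl) is the most acidic phenol, the 5-OH is hydrogen-bonded to the ketone and the 4′-OH is less acidic, so one equivalent of MOMCl goes to O-7.

Step 2
Reactants: 2 rac-5-hydroxy-2-(4-hydroxyphenyl)-7-(methoxymethoxy)chroman-4-one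
Product: 3 (2R)-5-hydroxy-2-(4-hydroxyphenyl)-7-(methoxymethoxy)chroman-4-one
Conditions: RuCl[(S,S)-TsDPEN](p-cymene) (1 mol %), HCO2H/Et3N (5:2), EtOAc, rt, stopped at about 55% conversion
Reagents that add atoms: none
Why: Noyori–Ikariya asymmetric transfer hydrogenation used as a kinetic resolution; the (2S)-flavanone is reduced much faster to the cis-(2S,4S)-flavan-4-ol, so the unreacted (2R)-ketone is recovered in high ee, which fixes the flavan stereocentre of the target.

Step 3
Reactants: 3 (2R)-5-hydroxy-2-(4-hydroxyphenyl)-7-(methoxymethoxy)chroman-4-one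
Product: 5 (2R)-2-(4-hydroxyphenyl)-7-(methoxymethoxy)chroman-5-ol, via bis(ethyl carbonate) 4 (not isolated)
Conditions: ClCO2Et, Et3N, THF, 0 °C; then NaBH4, H2O, 0 °C to rt; then 2 M NaOH, rt
Reagents that add atoms: none
Why: Ethyl chloroformate/NaBH4 deoxygenation of an ortho-hydroxyaryl ketone (hydride reduction, carbonate transfer and elimination to an ortho-quinone methide, second hydride addition); C-2 is not involved and NaOH cleaves the remaining 4′-carbonate.

Step 4
Reactants: 5 (2R)-2-(4-hydroxyphenyl)-7-(methoxymethoxy)chroman-5-ol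
Product: 6 (2R)-5-(benzyloxy)-2-[4-(benzyloxy)phenyl]-7-(methoxymethoxy)chromane
Conditions: BnBr (2.4 equiv), K2CO3, DMF, rt
Reagents that add atoms: benzyl bromide, BrCc1ccccc1
Why: Williamson etherification of both free phenols; the MOM ether is stable to base, which leaves O-7 as the only oxygen that can be unmasked later without hydrogenolysis.

Step 5
Reactants: 6 (2R)-5-(benzyloxy)-2-[4-(benzyloxy)phenyl]-7-(methoxymethoxy)chromane
Product: 7 (2R)-5-(benzyloxy)-2-[4-(benzyloxy)phenyl]-8-bromo-7-(methoxymethoxy)chromane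
Conditions: NBS (1.0 equiv), CH2Cl2, −78 to 0 °C
Reagents that add atoms: N-bromosuccinimide, O=C1CCC(=O)N1Br
Why: Electrophilic aromatic bromination of the phloroglucinol-type ring A, which occurs at C-8 in 5,7-di-O-alkylflavans (as with NBS on benzylated catechins) and leaves the less activated ring B untouched.

Step 6
Reactants: 8 1-(2,4,6-trihydroxyphenyl)ethanone
Product: 9 1-[2,4,6-tris(benzyloxy)phenyl]ethanone
Conditions: BnBr (3.5 equiv), K2CO3, DMF, 70 °C
Reagents that add atoms: benzyl bromide, BrCc1ccccc1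
Why: Exhaustive Williamson O-benzylation, with heating to overcome the ketone-chelated ortho-hydroxyl.

Step 7
Reactants: 7 (2R)-5-(benzyloxy)-2-[4-(benzyloxy)phenyl]-8-bromo-7-(methoxymethoxy)chromane; 9 1-[2,4,6-tris(benzyloxy)phenyl]ethanone
Product: 10 2-[(2R)-5-(benzyloxy)-2-[4-(benzyloxy)phenyl]-7-(methoxymethoxy)chroman-8-yl]-1-[2,4,6-tris(benzyloxy)phenyl]ethanone
Conditions: Pd2(dba)3 (2.5 mol %), XPhos (6 mol %), NaOtBu (2.2 equiv), toluene, 80 °C
Reagents that add atoms: none
Why: Buchwald–Hartwig-type Pd-catalysed α-arylation of a methyl ketone enolate; the enolate carbon is unhindered, the bulky biarylphosphine handles the di-ortho-substituted electron-rich bromide, and the acidic product enolate stops the reaction at monoarylation.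

Step 8
Reactants: 10 2-[(2R)-5-(benzyloxy)-2-[4-(benzyloxy)phenyl]-7-(methoxymethoxy)chroman-8-yl]-1-[2,4,6-tris(benzyloxy)phenyl]ethanone; 11 4-hydroxybenzaldehyde
Product: 12 (E)-2-[(2R)-5-(benzyloxy)-2-[4-(benzyloxy)phenyl]-7-(methoxymethoxy)chroman-8-yl]-3-(4-hydroxyphenyl)-1-[2,4,6-tris(benzyloxy)phenyl]prop-2-en-1-one
Conditions: piperidine (0.3 equiv), AcOH (0.3 equiv), toluene, reflux, Dean–Stark
Reagents that add atoms: none
Why: Knoevenagel-type aldol condensation of a deoxybenzoin with an aromatic aldehyde driven by azeotropic water removal; no ring closure can follow because every nucleophilic oxygen is still protected, and the alkene geometry (mainly E) is lost in step 10.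

Step 9
Reactants: 12 (E)-2-[(2R)-5-(benzyloxy)-2-[4-(benzyloxy)phenyl]-7-(methoxymethoxy)chroman-8-yl]-3-(4-hydroxyphenyl)-1-[2,4,6-tris(benzyloxy)phenyl]prop-2-en-1-one
Product: 13 (E)-2-[(2R)-5-(benzyloxy)-2-[4-(benzyloxy)phenyl]-7-hydroxychroman-8-yl]-1-[2,4-bis(benzyloxy)-6-hydroxyphenyl]-3-(4-hydroxyphenyl)prop-2-en-1-one
Conditions: BCl3 (3.5 equiv), CH2Cl2, −78 °C, 30 min; then aq. NaHCO3
Reagents that add atoms: none
Why: Lewis-acid ether cleavage under chelation control; at −78 °C BCl3 removes the acetal-type MOM ether and one benzyl ether ortho to the ketone (the boron chelate then protects the second ortho ether), while unchelated aryl benzyl ethers survive.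

Step 10
Reactants: 13 (E)-2-[(2R)-5-(benzyloxy)-2-[4-(benzyloxy)phenyl]-7-hydroxychroman-8-yl]-1-[2,4-bis(benzyloxy)-6-hydroxyphenyl]-3-(4-hydroxyphenyl)prop-2-en-1-one
Product: 14 [2,4-bis(benzyloxy)-6-hydroxyphenyl][(2R,8R,9R)-5-(benzyloxy)-2-[4-(benzyloxy)phenyl]-8-(4-hydroxyphenyl)-3,4,8,9-tetrahydro-2H-furo[2,3-h]chromen-9-yl]methanone
Conditions: (R)-TRIP (10 mol %), CHCl3, −20 °C
Reagents that add atoms: none
Why: Proposed new method: the bifunctional chiral phosphoric acid shuttles the phenolic proton of the 4-hydroxychalcone to the ketone oxygen to give a para-quinone methide enol held in a chiral hydrogen-bonded complex, the flavan 7-OH (more nucleophilic than the ketone-chelated phenol of ring A) adds to the quinone methide carbon in a 5-exo oxa-1,6-addition whose face is set by the catalyst and not by the remote flavan centre, so C-8 is formed (R) in the C–O bond-forming event and the enol is then protonated to the more stable 8,9-trans ketone, fixing C-9 as (R); the closest known reaction type is the chiral phosphoric acid-catalysed enantioselective 1,6-addition of nucleophiles to para-quinone methides generated in situ from para-hydroxystyrenes or para-hydroxybenzyl alcohols, here extended to a vinylogous quinone methide derived from a chalcone and to a ring closure that a direct 5-endo oxa-Michael addition would not allow.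

Step 11
Reactants: 14 [2,4-bis(benzyloxy)-6-hydroxyphenyl][(2R,8R,9R)-5-(benzyloxy)-2-[4-(benzyloxy)phenyl]-8-(4-hydroxyphenyl)-3,4,8,9-tetrahydro-2H-furo[2,3-h]chromen-9-yl]methanone
Product: 15 tetra-O-benzyl ether of the target [(2S,3S)-ketal core; (2R)-flavan; benzyl groups on O-5/O-7 of the chromanone unit and on O-5/O-4′ of the flavan unit]
Conditions: DDQ (1.05 equiv), CH2Cl2, −40 to 0 °C; filter, wash with aq. NaHCO3
Reagents that add atoms: none
Why: Oxidative C–H etherification of the DDQ type (as in the DDQ dehydrogenation of 2-(4-hydroxyaryl)dihydrobenzofurans and the DDQ conversion of para-methoxybenzyl ethers bearing a neighbouring hydroxyl into benzylidene acetals): hydride loss from the benzylic C-8–H para to the only oxidisable free phenol gives a para-quinone methide that the ortho-hydroxyl of the aroyl group captures 6-exo before the C-9 proton is lost, and because the ring fusion can only be cis the new ketal carbon is forced (S) by the untouched C-9 centre from step 10.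

Step 12
Reactants: 15 tetra-O-benzyl ether of the target [(2S,3S)-ketal core; (2R)-flavan; benzyl groups on O-5/O-7 of the chromanone unit and on O-5/O-4′ of the flavan unit]
Product: 16 CNP0179743.1 [(2S,3S)-5,7-dihydroxy-2-(4-hydroxyphenyl)chroman-4-one joined at C-3 to C-8 and through the C-2 ketal oxygen to C-7 of (2R)-5-hydroxy-2-(4-hydroxyphenyl)chromane]
Conditions: H2 (1 atm), Pd/C (10 wt %), EtOAc/MeOH (1:1), rt
Reagents that add atoms: none
Why: Neutral hydrogenolysis of the four aryl benzyl ethers, the deprotection used for acid- and base-sensitive A-type flavonoid ketals; no stereocentre is touched and the base-labile β-keto ketal never sees acid or base.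

## Compound list

1 | rac-naringenin (rac-5,7-dihydroxy-2-(4-hydroxyphenyl)chroman-4-one) | O=C1CC(c2ccc(O)cc2)Oc2cc(O)cc(O)c12 | starting material
2 | rac-5-hydroxy-2-(4-hydroxyphenyl)-7-(methoxymethoxy)chroman-4-one | O=C1CC(c2ccc(O)cc2)Oc2cc(OCOC)cc(O)c12 | intermediate
3 | (2R)-5-hydroxy-2-(4-hydroxyphenyl)-7-(methoxymethoxy)chroman-4-one | O=C1C[C@H](c2ccc(O)cc2)Oc2cc(OCOC)cc(O)c12 | intermediate
4 | ethyl 4-[(2R)-5-[(ethoxycarbonyl)oxy]-7-(methoxymethoxy)-4-oxochroman-2-yl]phenyl carbonate (bis(ethyl carbonate) of 3) | O=C1C[C@H](c2ccc(OC(=O)OCC)cc2)Oc2cc(OCOC)cc(OC(=O)OCC)c12 | intermediate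
5 | (2R)-2-(4-hydroxyphenyl)-7-(methoxymethoxy)chroman-5-ol | Oc1ccc(cc1)[C@H]1CCc2c(O)cc(OCOC)cc2O1 | intermediate
6 | (2R)-5-(benzyloxy)-2-[4-(benzyloxy)phenyl]-7-(methoxymethoxy)chromane | c1ccccc1COc1ccc(cc1)[C@H]1CCc2c(OCc3ccccc3)cc(OCOC)cc2O1 | intermediate
7 | (2R)-5-(benzyloxy)-2-[4-(benzyloxy)phenyl]-8-bromo-7-(methoxymethoxy)chromane | c1ccccc1COc1ccc(cc1)[C@H]1CCc2c(OCc3ccccc3)cc(OCOC)c(Br)c2O1 | intermediate
8 | 1-(2,4,6-trihydroxyphenyl)ethanone (phloroacetophenone) | CC(=O)c1c(O)cc(O)cc1O | starting material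
9 | 1-[2,4,6-tris(benzyloxy)phenyl]ethanone | CC(=O)c1c(OCc2ccccc2)cc(OCc2ccccc2)cc1OCc1ccccc1 | intermediate
10 | 2-[(2R)-5-(benzyloxy)-2-[4-(benzyloxy)phenyl]-7-(methoxymethoxy)chroman-8-yl]-1-[2,4,6-tris(benzyloxy)phenyl]ethanone | c1ccccc1COc1ccc(cc1)[C@H]1CCc2c(OCc3ccccc3)cc(OCOC)c(CC(=O)c3c(OCc4ccccc4)cc(OCc4ccccc4)cc3OCc3ccccc3)c2O1 | intermediate
11 | 4-hydroxybenzaldehyde | O=Cc1ccc(O)cc1 | starting material
12 | (E)-2-[(2R)-5-(benzyloxy)-2-[4-(benzyloxy)phenyl]-7-(methoxymethoxy)chroman-8-yl]-3-(4-hydroxyphenyl)-1-[2,4,6-tris(benzyloxy)phenyl]prop-2-en-1-one | c1ccccc1COc1ccc(cc1)[C@H]1CCc2c(OCc3ccccc3)cc(OCOC)c(/C(=C\c3ccc(O)cc3)C(=O)c3c(OCc4ccccc4)cc(OCc4ccccc4)cc3OCc3ccccc3)c2O1 | intermediate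
13 | (E)-2-[(2R)-5-(benzyloxy)-2-[4-(benzyloxy)phenyl]-7-hydroxychroman-8-yl]-1-[2,4-bis(benzyloxy)-6-hydroxyphenyl]-3-(4-hydroxyphenyl)prop-2-en-1-one | c1ccccc1COc1ccc(cc1)[C@H]1CCc2c(OCc3ccccc3)cc(O)c(/C(=C\c3ccc(O)cc3)C(=O)c3c(O)cc(OCc4ccccc4)cc3OCc3ccccc3)c2O1 | intermediate
14 | [2,4-bis(benzyloxy)-6-hydroxyphenyl][(2R,8R,9R)-5-(benzyloxy)-2-[4-(benzyloxy)phenyl]-8-(4-hydroxyphenyl)-3,4,8,9-tetrahydro-2H-furo[2,3-h]chromen-9-yl]methanone (8,9-trans) | O=C(c1c(O)cc(OCc2ccccc2)cc1OCc1ccccc1)[C@H]1[C@H](c2ccc(O)cc2)Oc2cc(OCc3ccccc3)c3CC[C@H](c4ccc(OCc5ccccc5)cc4)Oc3c21 | intermediate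
15 | tetra-O-benzyl ether of the target: (2S,3S)-ketal core with the 4-hydroxyphenyl on the ketal carbon free, (2R)-flavan, benzyl on O-5 and O-7 of the chromanone unit and on O-5 and O-4′ of the flavan unit | O=C1c2c(OCc3ccccc3)cc(OCc3ccccc3)cc2O[C@@]2(c3ccc(O)cc3)Oc3cc(OCc4ccccc4)c4c(c3[C@@H]12)O[C@@H](c1ccc(OCc5ccccc5)cc1)CC4 | intermediate
16 | CNP0179743.1: (2S,3S)-5,7-dihydroxy-2-(4-hydroxyphenyl)chroman-4-one joined at C-3 to C-8 and through the C-2 ketal oxygen to C-7 of (2R)-5-hydroxy-2-(4-hydroxyphenyl)chromane (cis-fused) | O=C1c2c(O)cc(O)cc2O[C@@]2(c3ccc(O)cc3)Oc3cc(O)c4c(c3[C@@H]12)O[C@@H](c1ccc(O)cc1)CC4 | target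

## Step count and risk

Total step count: 12. Longest linear sequence: 11 steps (steps 1 to 5, then 7 to 12); step 6 is the one-step side branch.

The three steps most likely to fail:

Step 10, the proposed new ring closure. The acid may fail to form the quinone methide enol, the chelated ring A phenol may close to a flavanone instead, or the catalyst may give poor selectivity at C-8. The fallback uses known chemistry and sets out from 13. NaOAc in refluxing EtOH effects the classical 2′-hydroxychalcone-to-flavanone oxa-Michael closure through the ring A phenol. It gives the (2S,3R)-trans-3-arylflavanone F1 together with its (2R,3S)-diastereomer F2. The two are diastereomers because of the (2R)-flavan centre, so they are separated by preparative HPLC, and F2 is re-equilibrated through the chalcone with the same base and recycled. F1 is then oxidised with DDQ at low temperature as in step 11; here the flavan 7-OH closes the five-membered ring on the quinone methide, as in the oxidative conversion of B-type into A-type proanthocyanidins. This comes back to the route at 15.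

Step 11, the oxidative ketalisation. The quinone methide may lose the C-9 proton to give the aromatic benzofuran faster than the chelated phenol closes the ring, or excess DDQ may attack the electron-rich flavan benzylic positions. The fallback sets out from 14 and separates oxidation from ring closure. DDQ in CH2Cl2/MeOH traps the quinone methide intermolecularly with the solvent (the known DDQ/methanol benzylic oxidation of para-hydroxybenzyl compounds) to give the 8-methoxy ketal F3 as a mixture of C-8 epimers. Acid-catalysed transketalisation of F3 (PPTS, 5 Å molecular sieves to take up methanol, toluene, rt) then closes the chromanone ring and comes back at 15.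

Step 7, the α-arylation. The bromide is di-ortho-substituted and electron-rich, so oxidative addition or reductive elimination may be slow and hydrodebromination may compete. The fallback reverses the polarity of the coupling and sets out from 7 and 9. Miyaura borylation of 7 (B2pin2, Pd(dppf)Cl2, KOAc, dioxane, 90 °C) gives the pinacol boronate F4. α-Bromination of 9 (CuBr2, EtOAc/CHCl3, reflux) gives the phenacyl bromide F5. Suzuki–Miyaura coupling of F4 with F5 (Pd(PPh3)4, K3PO4, toluene/H2O, 80 °C; the known synthesis of deoxybenzoins from arylboron reagents and α-bromoacetophenones) comes back to the route at 10.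

Further compounds
F1 | step 10 | (2S,3R)-5,7-bis(benzyloxy)-3-[(2R)-5-(benzyloxy)-2-[4-(benzyloxy)phenyl]-7-hydroxychroman-8-yl]-2-(4-hydroxyphenyl)chroman-4-one | O=C1c2c(OCc3ccccc3)cc(OCc3ccccc3)cc2O[C@H](c2ccc(O)cc2)[C@H]1c1c(O)cc(OCc2ccccc2)c2CC[C@H](c3ccc(OCc4ccccc4)cc3)Oc12
F2 | step 10 | (2R,3S)-5,7-bis(benzyloxy)-3-[(2R)-5-(benzyloxy)-2-[4-(benzyloxy)phenyl]-7-hydroxychroman-8-yl]-2-(4-hydroxyphenyl)chroman-4-one | O=C1c2c(OCc3ccccc3)cc(OCc3ccccc3)cc2O[C@@H](c2ccc(O)cc2)[C@@H]1c1c(O)cc(OCc2ccccc2)c2CC[C@H](c3ccc(OCc4ccccc4)cc3)Oc12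
F3 | step 11 | [2,4-bis(benzyloxy)-6-hydroxyphenyl][(2R,9S)-5-(benzyloxy)-2-[4-(benzyloxy)phenyl]-8-(4-hydroxyphenyl)-8-methoxy-3,4,8,9-tetrahydro-2H-furo[2,3-h]chromen-9-yl]methanone (mixture of C-8 epimers) | O=C(c1c(O)cc(OCc2ccccc2)cc1OCc1ccccc1)[C@H]1C(OC)(c2ccc(O)cc2)Oc2cc(OCc3ccccc3)c3CC[C@H](c4ccc(OCc5ccccc5)cc4)Oc3c21
F4 | step 7 | (2R)-5-(benzyloxy)-2-[4-(benzyloxy)phenyl]-7-(methoxymethoxy)-8-(4,4,5,5-tetramethyl-1,3,2-dioxaborolan-2-yl)chromane | c1ccccc1COc1ccc(cc1)[C@H]1CCc2c(OCc3ccccc3)cc(OCOC)c(B3OC(C)(C)C(C)(C)O3)c2O1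
F5 | step 7 | 2-bromo-1-[2,4,6-tris(benzyloxy)phenyl]ethanone | BrCC(=O)c1c(OCc2ccccc2)cc(OCc2ccccc2)cc1OCc1ccccc1
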